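## Structural features

Oppositin is an achiral 5,7-dimethoxyflavone: ring A is the benzenoid ring, ring C the fused 4-pyranone, ring B the phenyl group on C2. C6 of ring A is bonded directly to C2'' of a second, monocyclic 4-pyranone, ring D (O1'', C2'', C3''–H, C4''=O, C5''–OMe, C6''–Me). The C6–C2'' bond lies between the methoxy groups on C5 and C7, so it is the most hindered position of ring A and rings A and D are twisted against each other. Ring D offers only O1'' and C3''–H next to this axis, so no stable atropisomers are expected; there are no stereocentres, and nothing stereogenic has to survive to the end. The fragile groups are: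
- the two γ-pyranone rings, which are opened by hydroxide, alkoxides or hot amines;
- the 5-methoxy group peri to the C4 carbonyl, which chelating Lewis acids such as BBr3 or AlCl3 cleave;
- the electron-rich C8–H, which reacts with electrophilic halogen.

The real difficulty is to put a carbon substituent at C6 and not at C8, and to build a pyranone in which every ring atom carries a different substituent, without a late C–C coupling at the hindered C6. The key step uses the fact that C2'' and O1'' have the connectivity of a formyl group on C6, while C3'' to C6'' form a four-carbon 1,3-dioxygenated diene that can carry the C5'' methoxy and C6'' methyl groups from the start. The hindered C6–C2'' bond is therefore never made; it enters as the aryl–CHO bond of a symmetric benzaldehyde.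

## Logic of the disconnections

**15 to 13.** No skeletal bond is cut; two hydrogens are added across C2''–C3''. The reason is that 13, not 15, is the direct outcome of an aldehyde–diene cyclocondensation. The gain is that ring D becomes accessible from a formyl group. The demand on the forward step is a dehydrogenation that acts only at C3''–H and C2''–H and spares C8–H, the methoxy groups and both pyranone carbonyls; it also removes the racemic centre of 13. It runs through 14.

**13 to 6 and 11.** The bonds C2''–C3'' and O1''–C6'' are cut. This separates the whole of ring D except C2'' and O1'' from the flavone and turns the target into a flavone aldehyde and a five-carbon diene that already holds the C5'' methoxy and C6'' methyl groups. The forward step must form the C–C bond at a hindered, electron-rich formyl group, must use a monodentate Lewis acid that does not touch the 5-methoxy group, and must close the ring through 12 with loss of methanol.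

**6 to 2 and 3.** The bonds C4a–C4, C4–C3 and O1–C2 are cut, with carbon monoxide as the source of C4. Rings B and C come from an alkyne and a one-carbon unit, and ring A is reduced to an ortho-iodophenol. The forward step must insert carbon monoxide before the alkyne couples, must close 6-endo (through 4 and 5), and must tolerate the free formyl group.

**2 to 1.** The C–I bond is cut. In 1 the two positions ortho to the hydroxyl are equivalent, so the symmetry of 1 decides the C6 versus C8 question of the flavone and no regiochemical control is needed. The demand is mono-iodination only.

**11 to 10 to 9.** The O–Si bond and then one O–CH3 bond are cut. The diene becomes a symmetric β-diketone, so only one enol ether constitution is possible from 9. The forward steps need kinetic deprotonation of 10 at the acetyl methyl group and enol ether formation without a second ketalisation.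

**9 to 7.** The bond between the methoxy-bearing carbon and one acetyl group is cut. This leads to a three-carbon ketone of commerce. The acetylation must take place at the more substituted α-carbon of 7; acid-mediated enolisation should secure this, through 8.

## Other disconnections considered

**Alternative 1:** The cut runs through C3''–C4'' and O1''–C2'' of ring D. In the forward step 5-methoxy-2,2,6-trimethyl-4H-1,3-dioxin-4-one A2 would be heated so that cycloreversion releases acetyl(methoxy)ketene A3. A3 would add as a 1-oxadiene to the silyl enol ether {[1-(4-benzyloxy-2,6-dimethoxyphenyl)ethenyl]oxy}trimethylsilane A4, and the adduct would aromatise by eliminating its silyloxy group to give 2-(4-benzyloxy-2,6-dimethoxyphenyl)-5-methoxy-6-methyl-4H-pyran-4-one A1.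
- In its favour: ring D arrives at its final oxidation level, with no sp3 centre and no dehydrogenation. On this point the alternative is better than the chosen plan. The conditions are thermal and neutral, with no Lewis acid near a methoxy group.
- Equal to the chosen plan: the hindered aryl–C2'' bond is again inherited from a carbonyl compound, and ring C would be made by the same carbonylative annulation.
- Against it here: A2 is not an article of commerce and would have to be made first. A3 can dimerise, and the O1''–C2'' bond must form at a carbon shielded by a doubly ortho-substituted aryl group. Ring A of A1 is still a simple aryl ether, so debenzylation, ortho-iodination and carbonylative annulation would have to follow the key step. The annulation would then expose ring D to a hot secondary amine, which can open 4-pyranones.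
- Step economy: about three steps after the key step against one in the chosen plan, and a longer linear sequence overall.

**Alternative 2:** The cut runs through C4a–C5 and C8–C8a of ring A. In the forward step the diene benzyl 2-[benzyloxy(trimethylsilyloxy)methylidene]-3-methoxybut-3-enoate A7 would add to the nitrile-bearing double bond of 4-oxo-6-phenyl-4H-pyran-3-carbonitrile A6. Loss of the nitrile and of one oxygen substituent at C5 would aromatise the adduct to benzyl 5-hydroxy-7-methoxy-4-oxo-2-phenyl-4H-chromene-6-carboxylate A5.
- In its favour: the substitution pattern of ring A (5-oxygen, 6-carbon, 7-methoxy) is fixed by the polarity of the diene, with no electrophilic substitution. On the C6 versus C8 question it is the equal of the chosen plan, which relies on symmetry. The aromatisation has a strong driving force.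
- Against it here: ring D is not built at all. A5 carries only a carboxyl carbon on C6, and after methylation of the chelated 5-hydroxyl and reduction of the ester it would merely reach 6, which the chosen plan reaches in two steps. A6 and A7 both need several steps. A7 is a fully substituted push–pull diene whose s-cis conformer is crowded, so a stepwise Michael pathway with less regiocontrol is conceivable.
- Step economy: clearly inferior, by roughly six steps. Neither plan has a stereochemical problem, so they are equal there.

**Alternative 3:** The cut is the C5–C6 bond of ring A. In the forward step a base would deprotonate the C6 methylene of methyl 2-[3-(5-methoxy-6-methyl-4-oxo-4H-pyran-2-yl)-2-oxopropyl]-4-oxo-6-phenyl-4H-pyran-3-carboxylate A9. The carbanion would attack the ester, and enolisation would give 5,7-dihydroxy-6-(5-methoxy-6-methyl-4-oxo-4H-pyran-2-yl)flavone A8.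
- In its favour: the closure follows the polyketide logic. Both pyranones are already aromatic, ring A forms at the aromatic oxidation level, and no redox step or transition metal is needed. In redox economy it is better than the chosen plan, and it is convergent in principle.
- Against it here: A9 has three acidic sites (the C6 methylene, the C8 methylene and the C6'' methyl group) and two base-sensitive pyranones. O-acylation through the C7 enolate oxygen would also close a six-membered ring and competes with the C-acylation wanted. Making A9 is estimated at eight steps or more, and a double O-methylation of A8 must follow, slowed at the hydrogen-bonded 5-hydroxyl.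
- Equal to the chosen plan: that methylation poses no regiochemical problem, because both hydroxyls end as methyl ethers.
- Step economy: markedly longer, with more risk from base-labile intermediates.

Key step: step 6

Remarks on the chemistry:
- The cyclocondensation creates one stereocentre, C2'' of 13, which is formed racemic and removed in step 7. Compounds 12, 13 and 14 are therefore racemic and no stereocontrol is planned.
- The enol ether geometry of 10, 11 and 12 is drawn Z. Either isomer should converge on 13, because the ring closes by addition–elimination.
- The fully substituted terminus of 11 makes a concerted [4+2] unlikely, so step 6 is planned as a Mukaiyama aldol followed by acid cyclisation in the same flask.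
- More than two equivalents of BF3·OEt2 are used, because the chromone carbonyl binds the first.
- No protecting group is needed in either branch.

## Route

Step 1
Reactants: 1 4-hydroxy-2,6-dimethoxybenzaldehyde
Product: 2 4-hydroxy-3-iodo-2,6-dimethoxybenzaldehyde
Conditions: NIS (1.0 equiv), TFA (cat.), MeCN, 0 °C → rt
Reagents that add atoms: N-iodosuccinimide, O=C1CCC(=O)N1I
Why: Electrophilic aromatic iodination ortho to the free hydroxyl; the two open positions of 1 are equivalent by symmetry and each is activated by the hydroxyl and two methoxy groups. One equivalent of reagent should stop largely at the mono-iodide, because the first iodine adds steric bulk and slight deactivation.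

Step 2
Reactants: 2 4-hydroxy-3-iodo-2,6-dimethoxybenzaldehyde; 3 phenylacetylene
Product: 6 5,7-dimethoxy-4-oxo-2-phenyl-4H-chromene-6-carbaldehyde, via alkynone 4 (not isolated), via enaminone 5 (not isolated)
Conditions: PdCl2(PPh3)2 (5 mol %), CO (20 atm), Et2NH, 120 °C
Reagents that add atoms: carbon monoxide, [C-]#[O+]
Why: Carbonylative annulation of an ortho-iodophenol with a terminal alkyne (carbonylative Sonogashira-type coupling, then cyclisation): oxidative addition of the C–I bond to zerovalent palladium formed from PdCl2(PPh3)2, CO insertion to ArC(O)PdI(PPh3)2 and alkynyl transfer give 4. Diethylamine adds to 4 to give 5, and the ortho-hydroxyl displaces the amine by 6-endo addition–elimination, which closes ring C and avoids the 5-exo mode; the formyl group has no α-hydrogen and should engage the amine only reversibly.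

Step 3
Reactants: 7 methoxyacetone (1-methoxypropan-2-one)
Product: 9 3-methoxypentane-2,4-dione, via difluoroboron chelate 8 (not isolated)
Conditions: Ac2O, BF3·2AcOH, 0 °C → rt; then aq NaOAc, reflux
Reagents that add atoms: acetic anhydride, CC(=O)OC(C)=O
Why: BF3-mediated C-acetylation of a ketone with an anhydride, which proceeds through the more substituted enol and so places the acetyl group on the methoxy-bearing carbon. The diketone is trapped as chelate 8, which hot aqueous NaOAc hydrolyses.

Step 4
Reactants: 9 3-methoxypentane-2,4-dione
Product: 10 (3Z)-3,4-dimethoxypent-3-en-2-one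
Conditions: HC(OMe)3, TsOH·H2O (cat.), MeOH, rt
Reagents that add atoms: trimethyl orthoformate, COC(OC)OC
Why: Acid-catalysed enol ether formation from a β-diketone with an orthoformate (ketalisation, then loss of methanol into conjugation with the remaining carbonyl). Since 9 is symmetric only one constitution can form, and the conjugated product resists a second ketalisation.

Step 5
Reactants: 10 (3Z)-3,4-dimethoxypent-3-en-2-one
Product: 11 trimethyl{[(3Z)-3,4-dimethoxypenta-1,3-dien-2-yl]oxy}silane
Conditions: LiN(iPr)2, THF, −78 °C; then TMSCl, −78 → 0 °C
Reagents that add atoms: chlorotrimethylsilane, C[Si](C)(C)Cl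
Why: Kinetic α'-deprotonation of a β-alkoxy enone at the acetyl methyl group and O-silylation of the enolate, the standard way to 1-alkoxy-3-silyloxydienes. The C3=C4 double bond is not touched, so its geometry is retained.

Step 6
Reactants: 6 5,7-dimethoxy-4-oxo-2-phenyl-4H-chromene-6-carbaldehyde; 11 trimethyl{[(3Z)-3,4-dimethoxypenta-1,3-dien-2-yl]oxy}silane
Product: 13 rac-5,7-dimethoxy-6-(5-methoxy-6-methyl-4-oxo-3,4-dihydro-2H-pyran-2-yl)-2-phenyl-4H-chromen-4-one, via β-hydroxy enone 12 (not isolated)
Conditions: BF3·OEt2 (2.5 equiv), CH2Cl2, −78 → −20 °C; then TFA, 0 °C → rt
Reagents that add atoms: none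
Why: The closest known reaction type is the Lewis-acid cyclocondensation of aldehydes with 1-alkoxy-3-silyloxydienes (hetero-Diels–Alder in its stepwise form, Mukaiyama aldol then cyclisation). BF3 first saturates the more basic chromone C4 carbonyl and a second equivalent activates the formyl oxygen; the unhindered CH2 terminus of 11 then attacks the formyl carbon through an open transition state, forms C2''–C3'' and gives 12 as its boron aldolate. A concerted [4+2] path is not counted on, because the fully substituted C4 terminus of 11 disfavours the s-cis diene. On addition of TFA the C2'' hydroxyl adds to C6'' of the β-methoxy enone in a 6-endo-trig oxa-Michael step, and the mixed ketal so formed expels methanol to restore the vinylogous ester, which forms O1''–C6'' and closes ring D. C2'' is the only new stereocentre; nothing controls it, it forms racemic and is erased in step 7, and the enol ether geometry is lost in the addition–elimination. Regioselectivity follows from the polarity of 11, which is nucleophilic only at the silyl enol ether CH2 and, after the aldol, electrophilic only at the methoxy-bearing C6''. Chemoselectivity rests on the formyl group being the only electrophilic carbonyl of 6, the chromone C4 carbonyl being a vinylogous ester and C2 being blocked by phenyl. The monodentate Lewis acid at low temperature should leave the 5- and 7-methoxy groups intact, and the C5'' methoxy and C6'' methyl groups arrive in place from the diene.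

Step 7
Reactants: 13 rac-5,7-dimethoxy-6-(5-methoxy-6-methyl-4-oxo-3,4-dihydro-2H-pyran-2-yl)-2-phenyl-4H-chromen-4-one
Product: 15 oppositin (5,7-dimethoxy-6-(5-methoxy-6-methyl-4-oxo-4H-pyran-2-yl)-2-phenyl-4H-chromen-4-one), via silyl dienol ether 14 (not isolated)
Conditions: TMSOTf, Et3N, CH2Cl2, 0 °C; then Pd(OAc)2 (1.1 equiv), MeCN, rt
Reagents that add atoms: none
Why: Saegusa–Ito oxidation: soft enolisation at C3'', the only α-CH2, gives 14; enolate transfer from silicon to Pd(OAc)2 and β-hydride elimination of the C2''–H then give the aromatic 4-pyranone and remove the C2'' stereocentre. No electrophile that could attack C8 is present, and the flavone carbonyl is silylated only reversibly.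

## Compound list

1 | 4-hydroxy-2,6-dimethoxybenzaldehyde | COc1cc(O)cc(OC)c1C=O | starting material
2 | 4-hydroxy-3-iodo-2,6-dimethoxybenzaldehyde | COc1cc(O)c(I)c(OC)c1C=O | intermediate
3 | phenylacetylene | C#Cc1ccccc1 | starting material
4 | 4-hydroxy-2,6-dimethoxy-3-(3-phenylprop-2-ynoyl)benzaldehyde (alkynone, not isolated) | COc1cc(O)c(C(=O)C#Cc2ccccc2)c(OC)c1C=O | intermediate
5 | 3-[(2E)-3-(diethylamino)-3-phenylprop-2-enoyl]-4-hydroxy-2,6-dimethoxybenzaldehyde (enaminone, not isolated; geometry immaterial, drawn E) | CCN(CC)/C(=C/C(=O)c1c(O)cc(OC)c(C=O)c1OC)c1ccccc1 | intermediate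
6 | 5,7-dimethoxy-4-oxo-2-phenyl-4H-chromene-6-carbaldehyde | COc1cc2oc(-c3ccccc3)cc(=O)c2c(OC)c1C=O | intermediate
7 | methoxyacetone (1-methoxypropan-2-one) | COCC(C)=O | starting material
8 | difluoroboron chelate of 3-methoxypentane-2,4-dione (not isolated) | COC1=C(C)O[B-](F)(F)[O+]=C1C | intermediate
9 | 3-methoxypentane-2,4-dione | COC(C(C)=O)C(C)=O | intermediate
10 | (3Z)-3,4-dimethoxypent-3-en-2-one | CC(=O)/C(OC)=C(\C)OC | intermediate
11 | trimethyl{[(3Z)-3,4-dimethoxypenta-1,3-dien-2-yl]oxy}silane | C=C(O[Si](C)(C)C)/C(OC)=C(\C)OC | intermediate
12 | rac-6-[(4Z)-1-hydroxy-4,5-dimethoxy-3-oxohex-4-en-1-yl]-5,7-dimethoxy-2-phenyl-4H-chromen-4-one (β-hydroxy enone, not isolated) | COc1cc2oc(-c3ccccc3)cc(=O)c2c(OC)c1C(O)CC(=O)/C(OC)=C(\C)OC | intermediate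
13 | rac-5,7-dimethoxy-6-(5-methoxy-6-methyl-4-oxo-3,4-dihydro-2H-pyran-2-yl)-2-phenyl-4H-chromen-4-one | COc1cc2oc(-c3ccccc3)cc(=O)c2c(OC)c1C1CC(=O)C(OC)=C(C)O1 | intermediate
14 | rac-5,7-dimethoxy-6-[5-methoxy-6-methyl-4-(trimethylsilyloxy)-2H-pyran-2-yl]-2-phenyl-4H-chromen-4-one (silyl dienol ether, not isolated) | COc1cc2oc(-c3ccccc3)cc(=O)c2c(OC)c1C1C=C(O[Si](C)(C)C)C(OC)=C(C)O1 | intermediate
15 | oppositin, 5,7-dimethoxy-6-(5-methoxy-6-methyl-4-oxo-4H-pyran-2-yl)-2-phenyl-4H-chromen-4-one | COc1cc2oc(-c3ccccc3)cc(=O)c2c(OC)c1-c1cc(=O)c(OC)c(C)o1 | target

## Step count and risks

Total step count: 7. Longest linear sequence: 5 steps (7 → 9 → 10 → 11 → 13 → 15, steps 3 to 7). The other branch (1 → 2 → 6) has 2 steps before the union in step 6.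

Least certain steps:

**Step 6 (key step).** Three things may go wrong:
- Addition to the formyl group may be slow, since it lies between two methoxy groups and is conjugated to an electron-rich ring, so protodesilylation of 11 may outrun C–C bond formation.
- Under the acid the benzylic C2''–O bond of 12 may ionise and dehydrate to a dienone instead of closing the ring.
- Part of the Lewis acid is held by the chromone carbonyl.

Fallback, from 6 and 10, returning at 15: the lithium enolate of 10 (LiN(iPr)2, THF, −78 °C) would be added to 6 in a plain aldol reaction, and 12 would be isolated. Dess–Martin periodinane would oxidise 12 to the β-diketone 6-[(4Z)-4,5-dimethoxy-3-oxohex-4-enoyl]-5,7-dimethoxy-2-phenyl-4H-chromen-4-one F1. Acid (TFA, CH2Cl2) would close F1 through its enol oxygen onto C6'' with loss of methanol and give 15 directly. This avoids both the ionisable benzylic alcohol in acid and the dehydrogenation of step 7.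

**Step 7.** Three things may go wrong:
- The 2H-pyran dienol ether 14 may undergo electrocyclic ring opening or hydrolyse back to 13 before it meets Pd(OAc)2.
- Enolisation may take place towards the C6'' methyl group instead of C3''.
- β-Hydride elimination has to reach a hindered benzylic C–H and may be slow.

Fallback, from 13, returning at 15: deprotonation with LiN(SiMe3)2 in THF at −78 °C and trapping with PhSeCl should give trans-5,7-dimethoxy-6-[5-methoxy-6-methyl-4-oxo-3-(phenylselanyl)-3,4-dihydro-2H-pyran-2-yl]-2-phenyl-4H-chromen-4-one F2. Oxidation with H2O2 (pyridine, CH2Cl2, 0 °C) would give the selenoxide, whose syn-elimination with the cis C2''–H gives 15.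

**Step 2.** Three things may go wrong:
- The alkyne may couple before carbon monoxide is inserted at the hindered, electron-rich aryl–palladium bond, and the free phenol may then cyclise to a benzofuran.
- Closure may occur in the 5-exo mode.
- The formyl group may condense with the amine at 120 °C.

Fallback, from 2, returning at 6: acetylation (Ac2O, pyridine) would give 4-formyl-2-iodo-3,5-dimethoxyphenyl acetate F3. Carbonylative coupling with 3 at low temperature and pressure (PdCl2(PPh3)2, dppp, thiourea, Et2NH, DBU, CO 1 atm, 40 °C) would give the alkynone 4-formyl-3,5-dimethoxy-2-(3-phenylprop-2-ynoyl)phenyl acetate F4. The amine would then remove the acetyl group from F4 and cyclise it 6-endo to 6. The phenol stays masked until the acyl group is in place.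

**Step 3.** Acetylation may occur in part at the methyl side of 7 or on oxygen, and the strong acid may cause loss of methanol.

Fallback, from 7, returning at 9: thermodynamic silylation (TMSCl, Et3N, DMF, 80 °C) would give the more substituted enol ether (Z)-[(1-methoxyprop-1-en-2-yl)oxy]trimethylsilane F5, which fixes the site of reaction beforehand. C-acylation of F5 with acetyl chloride and ZnCl2 (CH2Cl2/Et2O, rt) would give 9.

## Further compounds

F1 | step 6 | 6-[(4Z)-4,5-dimethoxy-3-oxohex-4-enoyl]-5,7-dimethoxy-2-phenyl-4H-chromen-4-one | COc1cc2oc(-c3ccccc3)cc(=O)c2c(OC)c1C(=O)CC(=O)/C(OC)=C(\C)OC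
F2 | step 7 | trans-5,7-dimethoxy-6-[5-methoxy-6-methyl-4-oxo-3-(phenylselanyl)-3,4-dihydro-2H-pyran-2-yl]-2-phenyl-4H-chromen-4-one (racemic, one enantiomer drawn) | COc1cc2oc(-c3ccccc3)cc(=O)c2c(OC)c1[C@H]1OC(C)=C(OC)C(=O)[C@@H]1[Se]c1ccccc1
F3 | step 2 | 4-formyl-2-iodo-3,5-dimethoxyphenyl acetate | COc1cc(OC(C)=O)c(I)c(OC)c1C=O
F4 | step 2 | 4-formyl-3,5-dimethoxy-2-(3-phenylprop-2-ynoyl)phenyl acetate | COc1cc(OC(C)=O)c(C(=O)C#Cc2ccccc2)c(OC)c1C=O
F5 | step 3 | (Z)-[(1-methoxyprop-1-en-2-yl)oxy]trimethylsilane | CO/C=C(/C)O[Si](C)(C)C
A1 | alternative 1 | 2-(4-benzyloxy-2,6-dimethoxyphenyl)-5-methoxy-6-methyl-4H-pyran-4-one | COc1cc(OCc2ccccc2)cc(OC)c1-c1cc(=O)c(OC)c(C)o1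
A2 | alternative 1 | 5-methoxy-2,2,6-trimethyl-4H-1,3-dioxin-4-one | COC1=C(C)OC(C)(C)OC1=O
A3 | alternative 1 | acetyl(methoxy)ketene (2-methoxy-3-oxobut-1-en-1-one) | CC(=O)C(OC)=C=O
A4 | alternative 1 | {[1-(4-benzyloxy-2,6-dimethoxyphenyl)ethenyl]oxy}trimethylsilane | C=C(O[Si](C)(C)C)c1c(OC)cc(OCc2ccccc2)cc1OC
A5 | alternative 2 | benzyl 5-hydroxy-7-methoxy-4-oxo-2-phenyl-4H-chromene-6-carboxylate | COc1cc2oc(-c3ccccc3)cc(=O)c2c(O)c1C(=O)OCc1ccccc1
A6 | alternative 2 | 4-oxo-6-phenyl-4H-pyran-3-carbonitrile | N#Cc1coc(-c2ccccc2)cc1=O
A7 | alternative 2 | benzyl 2-[benzyloxy(trimethylsilyloxy)methylidene]-3-methoxybut-3-enoate (ketene acetal geometry not defined) | C=C(OC)C(C(=O)OCc1ccccc1)=C(OCc1ccccc1)O[Si](C)(C)C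
A8 | alternative 3 | 5,7-dihydroxy-6-(5-methoxy-6-methyl-4-oxo-4H-pyran-2-yl)-2-phenyl-4H-chromen-4-one | Oc1cc2oc(-c3ccccc3)cc(=O)c2c(O)c1-c1cc(=O)c(OC)c(C)o1
A9 | alternative 3 | methyl 2-[3-(5-methoxy-6-methyl-4-oxo-4H-pyran-2-yl)-2-oxopropyl]-4-oxo-6-phenyl-4H-pyran-3-carboxylate | COC(=O)c1c(CC(=O)Cc2cc(=O)c(OC)c(C)o2)oc(-c2ccccc2)cc1=O
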